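Dividing each target reading by its substrate charge is the easy first step.

| flask | substrate | free catalyst | time |
|---|---|---|---|
| alpha | 0.120 M | 0.00600 M |  |
| delta | 0.0600 M | 0.00600 M |  |
| epsilon | 0.180 M | 0.00600 M |  |
| eta | 0.120 M | 0.00900 M |  |
| gamma | 0.120 M | 0.00600 M | 76 min |

| run | time / min | [target] / M |
|---|---|---|
| alpha run | 0.76 | 0.0063 |
| alpha run | 1.4 | 0.0117 |
| alpha run | 2.8 | 0.0216 |
| alpha run | 5.2 | 0.0353 |
| alpha run | 10 | 0.0534 |
| alpha run | 19 | 0.0667 |
| delta run | 0.76 | 0.0029 |
| delta run | 1.4 | 0.0064 |
| delta run | 2.8 | 0.0116 |
| delta run | 5.2 | 0.0177 |
| delta run | 10 | 0.0287 |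
| delta run | 19 | 0.0365 |
| epsilon run | 0.76 | 0.0096 |
| epsilon run | 1.4 | 0.0169 |
| epsilon run | 2.8 | 0.0320 |
| epsilon run | 5.2 | 0.0533 |
| epsilon run | 10 | 0.0819 |
| epsilon run | 19 | 0.1015 |
| eta run | 0.76 | 0.0080 |
| eta run | 1.4 | 0.0143 |
| eta run | 2.8 | 0.0256 |
| eta run | 5.2 | 0.0429 |
| eta run | 10 | 0.0603 |
| eta run | 19 | 0.0724 |

(readings scatter by 0.001 M)

1. how the opening rate goes with [substrate] round the charge of the alpha run: the exponent of the rate at two percent of substrate gone to target (one fixed amount of target, the same in the runs compared)
2. how the opening rate goes with [free catalyst] round the charge of the alpha run: the exponent of the rate at two percent of substrate gone to target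
3. target in the gamma run at 76 min, as a share of the substrate charged
4. which of these the readings show (the catalyst dies by itself / the catalyst dies in pairs / the substrate kills the catalyst / the product decays)

- Overall: substrate -> target, with free catalyst as catalyst.
- Constant volume, constant temperature.
- An order is taken over about fifteen percent of the charge, up and down.

At 10 min, those fractions of the charge stand at 0.445 in alpha, 0.478 in delta and 0.455 in epsilon. That near overlap fits a rate in step with substrate, but a catalyst dying by itself or in pairs stays open at this point, so a frozen free catalyst, which makes the rate pseudo-first-order, is only a trial below. Summing the first two readings of each run gives rough orders, read at equal times, near 0.954 in substrate from epsilon against alpha and 0.528 in free catalyst from eta against alpha.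

The alpha reading at 2.8 min gives a formation constant of 0.0709 min⁻¹. At 14.5 min, midway between the last two alpha readings, that constant leaves a substrate fraction of 0.358, so target should be gaining 0.0254 min⁻¹. The readings show a gain of 0.0123 min⁻¹ at a target fraction of 0.500. The gap, divided by that fraction, is the loss constant, the share of standing target that goes per minute: 0.0261 min⁻¹.

Gamma repeats the alpha charge, so two consecutive steps with these constants give 21.1% at 76 min.

The weak link is that one midpoint in one flask. The same reckoning on epsilon gives 0.0260 min⁻¹. On eta, whose formation constant reads 0.0857 min⁻¹, it gives 0.0245 min⁻¹. In alpha, the first-order slope of substrate turned, read from target, stands at 0.0709 min⁻¹ up to 2.8 min, 0.0501 min⁻¹ between 5.2 min and 10 min, and 0.0248 min⁻¹ between 10 min and 19 min, so the drop comes late. A catalyst dying by itself or in pairs loses a steady or shrinking fraction of its activity per minute, which fits this late drop poorly, so the reading here is that the product decays.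

The forecast commits to orders of 0.97 and 0.55, 20% and the product decays, on the ground that “Consecutive first-order steps fit all the points”. Its yield lies below the 21.1% reckoned here.

The flask gives orders of 1.0 and 0.62, 22.3% in gamma, and the product decays.

    2 free catalyst ⇌ catalyst dimer, settled at all times (339.0 M⁻¹)
    free catalyst + substrate → target + free catalyst (31.20 M⁻¹ min⁻¹)
    target → decomposed product (0.02490 min⁻¹)

In the gamma run, the passing of target into decomposed product is the main reason that target stands at 22.3% of the charge. The same run without that step reaches 99.6%, and the step accounts for 99% of what is missing. The loss constant of 0.0261 min⁻¹ put gamma 1.2 percentage points below the flask's value. Set to zero, it leaves the turned share of substrate, 99.5%, for the run stored at 99.6%.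

The runs were computed from invented constants; scatter was added.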